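## Structural features

The target is a 2,3-dihydrobenzofuran in which the benzo ring A is fused to the dihydrofuran ring C. C2 carries a 4-hydroxyphenyl group (ring B), C3 a 2,4-dihydroxybenzoyl group (ring D), and C5, para to O1, a two-carbon link to a second 2,4-dihydroxyphenyl ketone (ring E). The only stereocentres, C2 (S) and C3 (S), are adjacent and trans, which is the thermodynamically preferred arrangement on ring C. C3–H is both benzylic and α to the ring D ketone, and O1 sits β to that ketone, so base can open ring C by E1cB (retro-oxa-Michael) to an achiral α-aryl chalcone and so erase both centres. C2–O1 is a 4-oxygenated benzylic aryl ether that can ionise in strong acid and can be cleaved by forcing hydrogenolysis, and five phenols have to be masked. The real difficulty is therefore the absolute configuration at C2 next to an acyl-bearing C3 that must be kept away from base, together with the 1,2,4-pattern of ring A. The key step uses the fact that ring A carries only O1 (at C7a), C3 (at C3a) and the C5 chain, with C4, C6 and C7 unsubstituted: C3a–C4 and C7a–C7 can come from a diyne tethered through C3, C2 and O1, and C5–C6 from a terminal alkyne.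

## Logic of the disconnections

27 to 26. The five O–CH2Ph bonds on rings B, D and E are cut. Benzyl is chosen because it leaves by neutral hydrogenolysis, the one deprotection mode that cannot trigger E1cB opening of ring C. There is no skeletal gain, but every earlier intermediate becomes free of acidic phenols. The forward step must stop before C2–O1 or an aryl ketone is reduced.

26 to 25 to 21 and 22. Both ketones are taken back to carbinols and the two C(carbinol)–C(aryl) bonds to rings D and E are cut. The two aroyl groups are identical, so each operation does double duty, and the C3 carbonyl appears only two steps from the end. What remains is a small dialdehyde and a purchasable aryl bromide. The nucleophile must add to the C3 aldehyde faster than it removes the doubly activated C3–H, which is why 22 is used as its organocerium derivative 24.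

21 to 20 to 19. Both aldehydes go back to primary alcohols; then the O–PMB bond at the C3 hydroxymethyl group is restored and C7–H becomes C7–Si. Alcohols carry these carbons safely through the alkyne chemistry, and the silyl group is the regiochemical control element of the ring construction. One acid treatment must remove both auxiliaries; at that stage C3 has no acidic hydrogen, so reversible ionisation of C2–O1 can only return the trans ring.

19 to 17 and 18. C3a–C7a, C4–C5 and C6–C7 are cut in a retro-[2+2+2] sense, which opens rings A and C together and moves both stereocentres into an acyclic tether. The forward step needs cross-selectivity and placement of the chain at C5, and it must run near room temperature, because 17 is a benzylic alkynyl ether. In 18 the hydroxyl is left free, which saves a protection step and one cation source in the later acid step.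

17 to 16 to 12. First C4–H is taken back to C4–SiMe3; then the O1–C7a bond of the ynol ether and the C7–Si bond are cut. The second alkyne must be masked while the lithium alkynyl ether 15 is silylated, and the two silyl groups must differ enough in lability for the smaller one to be removed alone. No base used here may disturb the propargylic C3–H.

12 to 9 and 10. The C2–C3 bond is cut. Both stereocentres arise as this bond forms: C3 by chirality transfer from 9 through the allenylzinc 11, C2 by the cyclic transition state, anti in the chain being trans on ring C. The gain is a purchasable aldehyde and a four-carbon mesylate. The demand is anti selectivity with an aromatic aldehyde; C2 remains correctable later under acid, C3 does not.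

9 to 8 to 7 to 4 and 5, and 4 to 1 and 2. The O–S bond, the carbinol C–H bond, the C(carbonyl)–C(sp) bond and the ether O–CH2 bond are cut in turn. Transfer hydrogenation of an alkynyl ketone sets the single stereocentre that all later stereochemistry derives from. A check of the descriptors shows that anti-(1S,2R) in 17, trans-(2S,3R) in 19 and trans-(2S,3S) in 27 describe the same spatial arrangement; the letter at C3 changes only because the CIP priorities change.

## Other disconnections considered

Alternative 1: The cut is C2–C3 of ring C. The diazoketone A1 loses nitrogen on the appropriate enantiomer of Rh2(PTTL)4, and the rhodium carbene inserts into one of the two enantiotopic benzylic C–H bonds of the OCH2Ar ether. This forms C2–C3, closes ring C and sets C2; DBU is then meant to bring C3 to trans, giving the bromide A2.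
- In favour: bond and stereocentres come from one catalytic step, the ring D ketone is in place from the start, and insertion into benzylic ether C–H bonds is well precedented for aryl diazo esters with this catalyst family.
- Against: the acceptor here is an aryl ketone, not an ester, so the enantioinduction is an extrapolation. The DBU treatment acts on exactly the β-aryloxy ketone that can open by E1cB and lose the C2 centre just set. The chain must still be attached at C5–Br by cross-coupling in the presence of that ketone.
- Comparison: this plan addresses the stereodiad of ring C directly, whereas the chosen plan sets it acyclically and spends its key step on the achiral ring A. Control is by catalyst here and by chirality transfer in the chosen plan. Alternative 1 is the better on step count and on having asymmetric catalysis at the ring-forming event. The chosen plan is the better in keeping the β-aryloxy ketone out of every basic step. The final deprotection is equal.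

Alternative 2: The cut is O1–C2. Under a chiral BINOL-derived phosphoric acid the α-aryl chalcone A3 shifts a proton from the ring B phenol to C3 and becomes a para-quinone methide. The ring A phenol then adds to the methide carbon and closes ring C, giving the tetrabenzyl ether A4.
- In favour: it is biomimetic and the whole carbon skeleton exists before ring closure. The tautomerisation turns a disfavoured 5-endo oxa-Michael addition into a 5-exo closure on an exocyclic double bond. It needs the fewest steps of all plans and no redox adjustment.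
- Against: both centres are set under reversible conditions. The acid that closes the ring can reopen it through the same quinone methide, so the enantiomeric purity rests on kinetic control that the product may not hold. C3 is set by protonation, which a chiral acid controls poorly.
- Comparison: Alternative 2 is the better on step count and atom economy. The chosen plan is the more secure on stereocontrol, because C3 is a non-epimerisable centre until two steps from the end and C2 is tied to it. The hydrogenolytic end-game is equal.

Alternative 3: The cuts are C3a–C3 and O1–C7a. With Pd(OAc)2, a phosphine, a bridgehead-substituted norbornene and Cs2CO3, the aryl iodide A5 forms an aryl–norbornyl palladacycle. This opens the enantiopure epoxide A6 at the carbon α to the ketone, norbornene is expelled, and the alkoxide closes O1–C7a. The product is the pentabenzyl ether A7, identical with 26.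
- In favour: it is the most convergent plan, C2 comes with retention from an accessible chalcone epoxide, and it lands directly on the penultimate compound of the chosen route. Because A5 has two equivalent ortho positions, ring A poses no regiochemical question; on this point Alternative 3 is better than the chosen plan, which needs a silyl group for the same purpose.
- Against: this annulation is established for epoxides opened at an unhindered CH2. Here the attack must go to a secondary α-keto carbon, in competition with opening at the more ionisable 4-benzyloxybenzylic carbon. The β-alkoxide ketone intermediate can fragment by retro-aldol, and the product is a β-aryloxy ketone held hot with carbonate, the conditions for E1cB racemisation.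
- Comparison: Alternative 3 is the better on convergence and step count. The chosen plan is the better on stereochemical security and on the number of mechanistic steps that must go an unprecedented way. The last step is equal.

Key step: step 8

Remark on numbering: dihydrobenzofuran numbering (O1, C2, C3, C3a, C4 to C7, C7a) is used for all ring compounds and for the atoms of acyclic precursors that become these positions.

Remark on the monoalkyne: pent-4-yn-1-ol is assumed to enter the cyclotrimerisation with its hydroxyl free, because Cp*RuCl-type catalysts tolerate alcohols; this changes a protecting group only.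

Step 1
Reactants: 1 4-methoxybenzyl alcohol; 2 2-chloro-N-methoxy-N-methylacetamide
Product: 4 N-methoxy-2-[(4-methoxybenzyl)oxy]-N-methylacetamide, via sodium 4-methoxybenzyl oxide 3 (not isolated)
Conditions: NaH, THF, 0 °C; then 2, Bu4NI (cat.), 0 °C to rt
Reagents that add atoms: none
Why: Williamson etherification; the preformed alkoxide displaces the activated α-chloride, and the N-methoxy-N-methylamide is a poor acyl donor towards alkoxide at this temperature.

Step 2
Reactants: 5 trimethylsilylacetylene; 4 N-methoxy-2-[(4-methoxybenzyl)oxy]-N-methylacetamide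
Product: 7 1-[(4-methoxybenzyl)oxy]-4-(trimethylsilyl)but-3-yn-2-one, via lithium trimethylsilylacetylide 6 (not isolated)
Conditions: n-BuLi, THF, −78 °C; then 4, −78 to −20 °C; quench into cold 1 M HCl
Reagents that add atoms: none
Why: Weinreb ketone synthesis; the chelated tetrahedral adduct stops at the ketone stage, and the acidic quench keeps the released N,O-dimethylhydroxylamine protonated so that it cannot add to the ynone.

Step 3
Reactants: 7 1-[(4-methoxybenzyl)oxy]-4-(trimethylsilyl)but-3-yn-2-one
Product: 8 (S)-1-[(4-methoxybenzyl)oxy]-4-(trimethylsilyl)but-3-yn-2-ol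
Conditions: Ru[(R,R)-TsNCH(Ph)CH(Ph)NH](p-cymene) (1 mol%), i-PrOH, rt
Reagents that add atoms: none
Why: Noyori asymmetric transfer hydrogenation of an alkynyl ketone; the alkyne takes the place an aryl group holds in aryl ketone reductions, so the (R,R)-catalyst should deliver hydride to the face that gives the alcohol drawn, which is S here because CH2O outranks the alkynyl carbon. The base-free amido complex spares the C–Si bond.

Step 4
Reactants: 8 (S)-1-[(4-methoxybenzyl)oxy]-4-(trimethylsilyl)but-3-yn-2-ol
Product: 9 (S)-1-[(4-methoxybenzyl)oxy]-4-(trimethylsilyl)but-3-yn-2-yl methanesulfonate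
Conditions: MsCl, Et3N, CH2Cl2, −78 to 0 °C
Reagents that add atoms: methanesulfonyl chloride CS(=O)(=O)Cl
Why: O-sulfonylation; no bond to the stereocentre is broken, so the configuration is retained.

Step 5
Reactants: 9 (S)-1-[(4-methoxybenzyl)oxy]-4-(trimethylsilyl)but-3-yn-2-yl methanesulfonate; 10 4-(benzyloxy)benzaldehyde
Product: 12 (1S,2R)-1-[4-(benzyloxy)phenyl]-2-{[(4-methoxybenzyl)oxy]methyl}-4-(trimethylsilyl)but-3-yn-1-ol, via allenylzinc reagent 11 (not isolated)
Conditions: Pd(OAc)2 (5 mol%), PPh3 (5 mol%), Et2Zn (3 equiv), THF, −78 to −20 °C; aq NH4Cl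
Reagents that add atoms: none
Why: Marshall propargylation; zerovalent palladium formed in the flask opens the mesylate anti (SN2') to an allenylpalladium, Et2Zn transmetalates it to the (aS)-allenylzinc 11, and 11 adds to 10 through a cyclic SE2' transition state. The propargylic centre (future C3, R) is fixed by centre-to-axis-to-centre chirality transfer from 9, and the carbinol centre (future C2, S) by the chair-like arrangement that keeps the aryl group of 10 away from the CH2OPMB substituent, which gives the anti adduct.

Step 6
Reactants: 12 (1S,2R)-1-[4-(benzyloxy)phenyl]-2-{[(4-methoxybenzyl)oxy]methyl}-4-(trimethylsilyl)but-3-yn-1-ol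
Product: 16 (1S,2R)-1-[4-(benzyloxy)phenyl]-2-{[(4-methoxybenzyl)oxy]methyl}-4-(trimethylsilyl)but-3-yn-1-yl (triethylsilyl)ethynyl ether, via potassium alkoxide 13 (not isolated), via dichlorovinyl ether 14 (not isolated), via lithium alkynyl ether 15 (not isolated)
Conditions: KH (1.5 equiv), THF, 0 °C to rt; Cl2C=CHCl (1.1 equiv), −50 °C to rt; n-BuLi (2.5 equiv), −78 to −40 °C; Et3SiCl, −78 to 0 °C
Reagents that add atoms: trichloroethylene ClC=C(Cl)Cl; chlorotriethylsilane CC[Si](Cl)(CC)CC
Why: Greene ynol ether synthesis in one flask; alkoxide 13 adds to dichloroacetylene generated from trichloroethylene to give the E-dichlorovinyl ether 14, n-BuLi converts 14 by elimination and chlorine–lithium exchange into 15, and Et3SiCl caps 15 at carbon. No bond to either stereocentre takes part.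

Step 7
Reactants: 16 (1S,2R)-1-[4-(benzyloxy)phenyl]-2-{[(4-methoxybenzyl)oxy]methyl}-4-(trimethylsilyl)but-3-yn-1-yl (triethylsilyl)ethynyl ether
Product: 17 (1S,2R)-1-[4-(benzyloxy)phenyl]-2-{[(4-methoxybenzyl)oxy]methyl}but-3-yn-1-yl (triethylsilyl)ethynyl ether
Conditions: K2CO3 (0.2 equiv), MeOH–THF, 0 °C
Reagents that add atoms: none
Why: base-catalysed methanolysis of a C(sp)–Si bond; the trimethylsilyl group on the carbon alkyne should be cleaved far faster than the more hindered triethylsilyl group on the ynol ether terminus. Carbonate is too weak to move the propargylic C3–H, and the electron-rich ynol ether does not accept methoxide.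

Step 8
Reactants: 17 (1S,2R)-1-[4-(benzyloxy)phenyl]-2-{[(4-methoxybenzyl)oxy]methyl}but-3-yn-1-yl (triethylsilyl)ethynyl ether; 18 pent-4-yn-1-ol
Product: 19 3-[(2S,3R)-2-[4-(benzyloxy)phenyl]-3-{[(4-methoxybenzyl)oxy]methyl}-7-(triethylsilyl)-2,3-dihydro-1-benzofuran-5-yl]propan-1-ol
Conditions: Cp*RuCl(cod) (5 mol%), 18 (3 equiv), ClCH2CH2Cl, rt, 17 added slowly by syringe pump
Reagents that add atoms: none
Why: Ruthenium-catalysed [2+2+2] cyclotrimerisation of a 1,6-diyne with a terminal alkyne; the closest known cases are Cp*RuCl-catalysed cycloadditions of unsymmetrical 1,6-diynes and the rhodium- or ruthenium-catalysed closure of nitrogen- and oxygen-linked diynes (ynamides to indolines, aryl alkynyl ethers to benzofurans). Loss of cod from the divalent ruthenium complex and oxidative cyclisation of the two alkynes of 17 form C3a–C7a and a ruthenacycle fused to the new five-membered ring, which closes ring C with the tether O1–C2–C3 inside the ring and both alkynes exo to it. Pent-4-yn-1-ol then inserts and reductive elimination forms C4–C5 and C6–C7, which closes ring A as the six-membered ring of the formal [2+2+2] annulation and returns the catalyst. No stereocentre is created; C2 and C3 are sp3 atoms of the tether, are never bonded to the metal and should keep their configuration under the neutral, non-oxidising conditions. Two selectivities are needed: cross-reaction over self-reaction, secured by slow addition of 17 to an excess of 18 and by the hindered silylated terminus; and C5 over C6, secured by the triethylsilyl group at the future C7, because the substituted alkyne carbon bonds to the unhindered C4 terminus and leaves its CH next to silicon. Room temperature matters, since a benzylic alkynyl ether such as 17 rearranges sigmatropically on heating.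

Step 9
Reactants: 19 3-[(2S,3R)-2-[4-(benzyloxy)phenyl]-3-{[(4-methoxybenzyl)oxy]methyl}-7-(triethylsilyl)-2,3-dihydro-1-benzofuran-5-yl]propan-1-ol
Product: 20 3-[(2S,3R)-2-[4-(benzyloxy)phenyl]-3-(hydroxymethyl)-2,3-dihydro-1-benzofuran-5-yl]propan-1-ol
Conditions: CF3CO2H–CH2Cl2 (1:4), 1,3-dimethoxybenzene (6 equiv), 0 °C to rt; NaHCO3, MeOH–H2O work-up
Reagents that add atoms: none
Why: The acid ionises the 4-methoxybenzyl ether, whose cation is trapped by 1,3-dimethoxybenzene (Friedel–Crafts), and ipso-protonates C7, ortho to O1, so that the triethylsilyl group leaves (protodesilylation). C3 has no acidic hydrogen here, so even reversible ionisation of C2–O1 can only return the trans ring; the benzyl aryl ether is stable to this acid, and the methanolic bicarbonate work-up frees any trifluoroacetylated hydroxyl.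

Step 10
Reactants: 20 3-[(2S,3R)-2-[4-(benzyloxy)phenyl]-3-(hydroxymethyl)-2,3-dihydro-1-benzofuran-5-yl]propan-1-ol
Product: 21 (2S,3S)-2-[4-(benzyloxy)phenyl]-5-(3-oxopropyl)-2,3-dihydro-1-benzofuran-3-carbaldehyde
Conditions: Dess–Martin periodinane (2.5 equiv), NaHCO3, CH2Cl2, 0 °C to rt; used crude at once
Reagents that add atoms: none
Why: Dess–Martin oxidation of both primary alcohols under near-neutral conditions; nothing present is basic enough to enolise the new C3 aldehyde or to open ring C by E1cB.

Step 11
Reactants: 21 (2S,3S)-2-[4-(benzyloxy)phenyl]-5-(3-oxopropyl)-2,3-dihydro-1-benzofuran-3-carbaldehyde; 22 1-bromo-2,4-bis(benzyloxy)benzene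
Product: 25 1-[2,4-bis(benzyloxy)phenyl]-3-[(2S,3R)-2-[4-(benzyloxy)phenyl]-3-{[2,4-bis(benzyloxy)phenyl](hydroxy)methyl}-2,3-dihydro-1-benzofuran-5-yl]propan-1-ol (mixture of carbinol epimers), via aryllithium 23 (not isolated), via arylcerium dichloride 24 (not isolated)
Conditions: 22 (2.6 equiv), n-BuLi (2.5 equiv), THF, −78 °C; anhydrous CeCl3 (2.8 equiv), −78 °C; then 21, −78 °C; aq NH4Cl
Reagents that add atoms: none
Why: Bromine–lithium exchange gives 23, transmetalation to the organocerium reagent 24 lowers the basicity, and 24 should add 1,2 to both aldehydes faster than it removes the doubly activated C3–H. The two new carbinol centres are formed without control and are destroyed in the next step.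

Step 12
Reactants: 25 1-[2,4-bis(benzyloxy)phenyl]-3-[(2S,3R)-2-[4-(benzyloxy)phenyl]-3-{[2,4-bis(benzyloxy)phenyl](hydroxy)methyl}-2,3-dihydro-1-benzofuran-5-yl]propan-1-ol
Product: 26 1-[2,4-bis(benzyloxy)phenyl]-3-[(2S,3S)-3-[2,4-bis(benzyloxy)benzoyl]-2-[4-(benzyloxy)phenyl]-2,3-dihydro-1-benzofuran-5-yl]propan-1-one
Conditions: Dess–Martin periodinane (3 equiv), CH2Cl2, 0 °C to rt
Reagents that add atoms: none
Why: Dess–Martin oxidation of both benzylic secondary alcohols; the medium is neutral to weakly acidic, so the β-aryloxy ketone cannot open by E1cB, and acid-catalysed enolisation at C3 could only return the favoured trans isomer.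

Step 13
Reactants: 26 1-[2,4-bis(benzyloxy)phenyl]-3-[(2S,3S)-3-[2,4-bis(benzyloxy)benzoyl]-2-[4-(benzyloxy)phenyl]-2,3-dihydro-1-benzofuran-5-yl]propan-1-one
Product: 27 1-(2,4-dihydroxyphenyl)-3-[(2S,3S)-3-(2,4-dihydroxybenzoyl)-2-(4-hydroxyphenyl)-2,3-dihydro-1-benzofuran-5-yl]propan-1-one
Conditions: H2 (1 atm), 10% Pd/C, EtOAc–MeOH, rt; stopped after uptake of five equivalents
Reagents that add atoms: none
Why: Hydrogenolysis of five benzyl ethers over palladium under neutral conditions, so base-induced opening of ring C cannot occur; 2-hydroxyaryl ketones and the C2–O1 ether should be reduced more slowly than O-benzyl groups at atmospheric pressure.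

## Compound list

1 | 4-methoxybenzyl alcohol | COc1ccc(CO)cc1 | starting material
2 | 2-chloro-N-methoxy-N-methylacetamide | CON(C)C(=O)CCl | starting material
3 | sodium 4-methoxybenzyl oxide | COc1ccc(C[O-])cc1.[Na+] | intermediate (not isolated)
4 | N-methoxy-2-[(4-methoxybenzyl)oxy]-N-methylacetamide | CON(C)C(=O)COCc1ccc(OC)cc1 | intermediate
5 | trimethylsilylacetylene | C#C[Si](C)(C)C | starting material
6 | lithium (trimethylsilyl)acetylide | [Li]C#C[Si](C)(C)C | intermediate (not isolated)
7 | 1-[(4-methoxybenzyl)oxy]-4-(trimethylsilyl)but-3-yn-2-one | C[Si](C)(C)C#CC(=O)COCc1ccc(OC)cc1 | intermediate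
8 | (S)-1-[(4-methoxybenzyl)oxy]-4-(trimethylsilyl)but-3-yn-2-ol | C[Si](C)(C)C#C[C@H](O)COCc1ccc(OC)cc1 | intermediate
9 | (S)-1-[(4-methoxybenzyl)oxy]-4-(trimethylsilyl)but-3-yn-2-yl methanesulfonate | C[Si](C)(C)C#C[C@H](OS(C)(=O)=O)COCc1ccc(OC)cc1 | intermediate
10 | 4-(benzyloxy)benzaldehyde | O=Cc1ccc(OCc2ccccc2)cc1 | starting material
11 | ethyl[(aS)-4-[(4-methoxybenzyl)oxy]-1-(trimethylsilyl)buta-1,2-dien-1-yl]zinc | CC[Zn]C([Si](C)(C)C)=[C@@]=C([H])COCc1ccc(OC)cc1 | intermediate (not isolated)
12 | (1S,2R)-1-[4-(benzyloxy)phenyl]-2-{[(4-methoxybenzyl)oxy]methyl}-4-(trimethylsilyl)but-3-yn-1-ol (anti) | C[Si](C)(C)C#C[C@H](COCc1ccc(OC)cc1)[C@@H](c1ccc(OCc2ccccc2)cc1)O | intermediate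
13 | potassium alkoxide of 12 | C[Si](C)(C)C#C[C@H](COCc1ccc(OC)cc1)[C@@H](c1ccc(OCc2ccccc2)cc1)[O-].[K+] | intermediate (not isolated)
14 | (E)-1,2-dichlorovinyl ether of 12 | C[Si](C)(C)C#C[C@H](COCc1ccc(OC)cc1)[C@@H](c1ccc(OCc2ccccc2)cc1)O/C(Cl)=C\Cl | intermediate (not isolated)
15 | lithium acetylide of the ethynyl ether of 12 | C[Si](C)(C)C#C[C@H](COCc1ccc(OC)cc1)[C@@H](c1ccc(OCc2ccccc2)cc1)OC#C[Li] | intermediate (not isolated)
16 | (1S,2R)-1-[4-(benzyloxy)phenyl]-2-{[(4-methoxybenzyl)oxy]methyl}-4-(trimethylsilyl)but-3-yn-1-yl (triethylsilyl)ethynyl ether | C[Si](C)(C)C#C[C@H](COCc1ccc(OC)cc1)[C@@H](c1ccc(OCc2ccccc2)cc1)OC#C[Si](CC)(CC)CC | intermediate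
17 | (1S,2R)-1-[4-(benzyloxy)phenyl]-2-{[(4-methoxybenzyl)oxy]methyl}but-3-yn-1-yl (triethylsilyl)ethynyl ether (anti diyne) | C#C[C@H](COCc1ccc(OC)cc1)[C@@H](c1ccc(OCc2ccccc2)cc1)OC#C[Si](CC)(CC)CC | intermediate
18 | pent-4-yn-1-ol | C#CCCCO | starting material
19 | 3-[(2S,3R)-2-[4-(benzyloxy)phenyl]-3-{[(4-methoxybenzyl)oxy]methyl}-7-(triethylsilyl)-2,3-dihydro-1-benzofuran-5-yl]propan-1-ol (trans) | OCCCc1cc([Si](CC)(CC)CC)c2c(c1)[C@H](COCc1ccc(OC)cc1)[C@@H](c1ccc(OCc3ccccc3)cc1)O2 | intermediate
20 | 3-[(2S,3R)-2-[4-(benzyloxy)phenyl]-3-(hydroxymethyl)-2,3-dihydro-1-benzofuran-5-yl]propan-1-ol | OCCCc1ccc2c(c1)[C@H](CO)[C@@H](c1ccc(OCc3ccccc3)cc1)O2 | intermediate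
21 | (2S,3S)-2-[4-(benzyloxy)phenyl]-5-(3-oxopropyl)-2,3-dihydro-1-benzofuran-3-carbaldehyde | O=CCCc1ccc2c(c1)[C@H](C=O)[C@@H](c1ccc(OCc3ccccc3)cc1)O2 | intermediate
22 | 1-bromo-2,4-bis(benzyloxy)benzene | Brc1ccc(OCc2ccccc2)cc1OCc1ccccc1 | starting material
23 | [2,4-bis(benzyloxy)phenyl]lithium | [Li]c1ccc(OCc2ccccc2)cc1OCc1ccccc1 | intermediate (not isolated)
24 | [2,4-bis(benzyloxy)phenyl]cerium dichloride | Cl[Ce](Cl)c1ccc(OCc2ccccc2)cc1OCc1ccccc1 | intermediate (not isolated)
25 | 1-[2,4-bis(benzyloxy)phenyl]-3-[(2S,3R)-2-[4-(benzyloxy)phenyl]-3-{[2,4-bis(benzyloxy)phenyl](hydroxy)methyl}-2,3-dihydro-1-benzofuran-5-yl]propan-1-ol, both carbinol carbons undefined | OC(CCc1ccc2c(c1)[C@H](C(O)c3ccc(OCc4ccccc4)cc3OCc3ccccc3)[C@@H](c3ccc(OCc4ccccc4)cc3)O2)c1ccc(OCc2ccccc2)cc1OCc1ccccc1 | intermediate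
26 | 1-[2,4-bis(benzyloxy)phenyl]-3-[(2S,3S)-3-[2,4-bis(benzyloxy)benzoyl]-2-[4-(benzyloxy)phenyl]-2,3-dihydro-1-benzofuran-5-yl]propan-1-one | O=C(CCc1ccc2c(c1)[C@H](C(=O)c3ccc(OCc4ccccc4)cc3OCc3ccccc3)[C@@H](c3ccc(OCc4ccccc4)cc3)O2)c1ccc(OCc2ccccc2)cc1OCc1ccccc1 | intermediate
27 | 1-(2,4-dihydroxyphenyl)-3-[(2S,3S)-3-(2,4-dihydroxybenzoyl)-2-(4-hydroxyphenyl)-2,3-dihydro-1-benzofuran-5-yl]propan-1-one | O=C(CCc1ccc2c(c1)[C@H](C(=O)c1ccc(O)cc1O)[C@@H](c1ccc(O)cc1)O2)c1ccc(O)cc1O | target

## Step count and least certain steps

Total: 13 steps. Longest linear sequence: 13 steps, from 1 and 2 to 27; compounds 5, 10, 18 and 22 enter as purchased materials.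

Step 8 (key step). The most likely failure is slow oxidative cyclisation at ruthenium, because one alkyne of 17 is both oxygen-substituted and capped by a bulky silyl group; decomposition of the benzylic ynol ether or self-reaction of 18 could then outrun the cross-reaction. The second risk is incomplete steering of the chain to C5 by a single silyl group. The fallback removes the regiochemical question and the silyl group together. It sets out from 16: Bu4NF buffered with AcOH in THF at −20 °C removes both silyl groups and should give the doubly terminal diyne F1. RhCl(PPh3)3 under acetylene (1 atm) in toluene at rt closes rings A and C to the 5-unsubstituted dihydrobenzofuran F2. N-Iodosuccinimide in MeCN at 0 °C iodinates C5, para to O1, to give the iodide F3. A Heck reaction with allyl alcohol (Pd(OAc)2, Bu4NCl, NaHCO3, DMF, 50 °C) gives the 3-arylpropanal F4, and NaBH4 in MeOH gives the alcohol F5. The conditions of step 9 then remove the 4-methoxybenzyl group, and the route is rejoined at 20.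

Step 5. The most likely failure is weak anti/syn discrimination, because an aromatic aldehyde is less biased in the cyclic transition state than a branched aliphatic one; this affects the carbinol centre only. A lesser risk is loss of the 4-methoxybenzyl alkoxide from 11 before it adds. The centre that becomes C3 comes by chirality transfer and is not at stake. The fallback replaces kinetic control at C2 by thermodynamic control. It sets out from the unseparated product of step 5, that is 12 together with its syn epimer F6, and takes the mixture through steps 6 to 8 unchanged. The epimeric series runs through the potassium alkoxide F7, the dichlorovinyl ether F8, the lithium alkynyl ether F9, the bis-silyl diyne F10 and the syn diyne F11 to the cis dihydrobenzofuran F12, formed beside 19. In the acid of step 9, run longer or with a trace of CF3SO3H, the cis ring should open reversibly at C2–O1 to the 4-benzyloxybenzylic cation and close again trans under the control of the fixed C3 centre. Both series then meet at 20.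

Step 6. The most likely failure is transfer of the trimethylsilyl group from carbon to the potassium alkoxide of a second molecule, or incomplete conversion of 14 into 15, since this sequence asks a hindered benzylic alkoxide to survive KH and then excess n-BuLi. The fallback builds the ynol carbons from a formate and avoids KH and dichloroacetylene. It sets out from 12: HCO2H, DCC and DMAP (cat.) give the formate F13, and dichloromethylenation with PPh3 and CCl4 in THF at 60 °C gives the 2,2-dichlorovinyl ether F14. n-BuLi (2.2 equiv) at −78 °C converts F14 into 15, and Et3SiCl then gives 16, where the route is rejoined.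

Step 9. The most likely failure is irreversible capture of a carbocation at the wrong place: the ring-opened C2 cation by the arene scavenger, or benzylation of ring A by the 4-methoxybenzyl cation. The cause is that all three electron-rich sites are exposed to acid at once. The fallback generates no carbocation. It sets out from 19: DDQ in CH2Cl2–pH 7 buffer at 0 °C cleaves the 4-methoxybenzyl ether oxidatively to the silyl diol F15. KOSiMe3 (cat.) in wet DMSO at 60 °C then removes the C7 silyl group by base-catalysed protodesilylation; this is harmless here because C3 has no acidic hydrogen. The route is rejoined at 20.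

Step 11. The most likely failure is deprotonation of C3–H of 21 in competition with addition, followed by E1cB opening of ring C and loss of configuration at C2 and C3. The fallback makes the aryl ketones without a basic carbanion. It sets out from 21: Pinnick oxidation (NaClO2, NaH2PO4, 2-methylbut-2-ene, t-BuOH–H2O) gives the diacid F16, and EtSH, EDC and DMAP (cat.) give the bis(S-ethyl thioester) F17. Compound 22 is converted through 23 with B(Oi-Pr)3 and aqueous acid into the boronic acid F18. A double Liebeskind–Srogl coupling of F17 with F18 (Pd2(dba)3, tri(2-furyl)phosphine, CuTC (copper thiophene-2-carboxylate), THF, 50 °C) gives 26 directly, so that 25 and step 12 are bypassed.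

Step 13. The most likely failure is hydrogenolysis running past debenzylation, by reductive cleavage of the benzylic C2–O1 bond or reduction of the ring D ketone, because both sit on the same catalyst surface as the benzyl ethers. The fallback is a Lewis acid debenzylation. It sets out from 26: BCl3 with pentamethylbenzene as cation scavenger in CH2Cl2 at −78 °C should give 27 directly, without any new intermediate.

## Further compounds

F1 | step 8 | (1S,2R)-1-[4-(benzyloxy)phenyl]-2-{[(4-methoxybenzyl)oxy]methyl}but-3-yn-1-yl ethynyl ether | C#C[C@H](COCc1ccc(OC)cc1)[C@@H](c1ccc(OCc2ccccc2)cc1)OC#C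
F2 | step 8 | (2S,3R)-2-[4-(benzyloxy)phenyl]-3-{[(4-methoxybenzyl)oxy]methyl}-2,3-dihydro-1-benzofuran | c1ccc2c(c1)[C@H](COCc1ccc(OC)cc1)[C@@H](c1ccc(OCc3ccccc3)cc1)O2
F3 | step 8 | (2S,3R)-2-[4-(benzyloxy)phenyl]-5-iodo-3-{[(4-methoxybenzyl)oxy]methyl}-2,3-dihydro-1-benzofuran | Ic1ccc2c(c1)[C@H](COCc1ccc(OC)cc1)[C@@H](c1ccc(OCc3ccccc3)cc1)O2
F4 | step 8 | 3-[(2S,3R)-2-[4-(benzyloxy)phenyl]-3-{[(4-methoxybenzyl)oxy]methyl}-2,3-dihydro-1-benzofuran-5-yl]propanal | O=CCCc1ccc2c(c1)[C@H](COCc1ccc(OC)cc1)[C@@H](c1ccc(OCc3ccccc3)cc1)O2
F5 | step 8 | 3-[(2S,3R)-2-[4-(benzyloxy)phenyl]-3-{[(4-methoxybenzyl)oxy]methyl}-2,3-dihydro-1-benzofuran-5-yl]propan-1-ol | OCCCc1ccc2c(c1)[C@H](COCc1ccc(OC)cc1)[C@@H](c1ccc(OCc3ccccc3)cc1)O2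
F6 | step 5 | (1R,2R)-1-[4-(benzyloxy)phenyl]-2-{[(4-methoxybenzyl)oxy]methyl}-4-(trimethylsilyl)but-3-yn-1-ol (syn) | C[Si](C)(C)C#C[C@H](COCc1ccc(OC)cc1)[C@H](c1ccc(OCc2ccccc2)cc1)O
F7 | step 5 | potassium alkoxide of F6 | C[Si](C)(C)C#C[C@H](COCc1ccc(OC)cc1)[C@H](c1ccc(OCc2ccccc2)cc1)[O-].[K+]
F8 | step 5 | (E)-1,2-dichlorovinyl ether of F6 | C[Si](C)(C)C#C[C@H](COCc1ccc(OC)cc1)[C@H](c1ccc(OCc2ccccc2)cc1)O/C(Cl)=C\Cl
F9 | step 5 | lithium acetylide of the ethynyl ether of F6 | C[Si](C)(C)C#C[C@H](COCc1ccc(OC)cc1)[C@H](c1ccc(OCc2ccccc2)cc1)OC#C[Li]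
F10 | step 5 | (1R,2R)-1-[4-(benzyloxy)phenyl]-2-{[(4-methoxybenzyl)oxy]methyl}-4-(trimethylsilyl)but-3-yn-1-yl (triethylsilyl)ethynyl ether | C[Si](C)(C)C#C[C@H](COCc1ccc(OC)cc1)[C@H](c1ccc(OCc2ccccc2)cc1)OC#C[Si](CC)(CC)CC
F11 | step 5 | (1R,2R)-1-[4-(benzyloxy)phenyl]-2-{[(4-methoxybenzyl)oxy]methyl}but-3-yn-1-yl (triethylsilyl)ethynyl ether (syn diyne) | C#C[C@H](COCc1ccc(OC)cc1)[C@H](c1ccc(OCc2ccccc2)cc1)OC#C[Si](CC)(CC)CC
F12 | step 5 | 3-[(2R,3R)-2-[4-(benzyloxy)phenyl]-3-{[(4-methoxybenzyl)oxy]methyl}-7-(triethylsilyl)-2,3-dihydro-1-benzofuran-5-yl]propan-1-ol (cis) | OCCCc1cc([Si](CC)(CC)CC)c2c(c1)[C@H](COCc1ccc(OC)cc1)[C@H](c1ccc(OCc3ccccc3)cc1)O2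
F13 | step 6 | (1S,2R)-1-[4-(benzyloxy)phenyl]-2-{[(4-methoxybenzyl)oxy]methyl}-4-(trimethylsilyl)but-3-yn-1-yl formate | C[Si](C)(C)C#C[C@H](COCc1ccc(OC)cc1)[C@@H](c1ccc(OCc2ccccc2)cc1)OC=O
F14 | step 6 | 2,2-dichlorovinyl ether of 12 | C[Si](C)(C)C#C[C@H](COCc1ccc(OC)cc1)[C@@H](c1ccc(OCc2ccccc2)cc1)OC=C(Cl)Cl
F15 | step 9 | 3-[(2S,3R)-2-[4-(benzyloxy)phenyl]-3-(hydroxymethyl)-7-(triethylsilyl)-2,3-dihydro-1-benzofuran-5-yl]propan-1-ol | OCCCc1cc([Si](CC)(CC)CC)c2c(c1)[C@H](CO)[C@@H](c1ccc(OCc3ccccc3)cc1)O2
F16 | step 11 | (2S,3S)-2-[4-(benzyloxy)phenyl]-5-(2-carboxyethyl)-2,3-dihydro-1-benzofuran-3-carboxylic acid | OC(=O)CCc1ccc2c(c1)[C@H](C(=O)O)[C@@H](c1ccc(OCc3ccccc3)cc1)O2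
F17 | step 11 | S-ethyl (2S,3S)-2-[4-(benzyloxy)phenyl]-5-[3-(ethylsulfanyl)-3-oxopropyl]-2,3-dihydro-1-benzofuran-3-carbothioate | CCSC(=O)CCc1ccc2c(c1)[C@H](C(=O)SCC)[C@@H](c1ccc(OCc3ccccc3)cc1)O2
F18 | step 11 | [2,4-bis(benzyloxy)phenyl]boronic acid | OB(O)c1ccc(OCc2ccccc2)cc1OCc1ccccc1
F0 | step 13 | none | none
A1 | alternative 1 | 1-[2,4-bis(benzyloxy)phenyl]-2-(5-bromo-2-{[4-(benzyloxy)benzyl]oxy}phenyl)-2-diazoethan-1-one | [N-]=[N+]=C(C(=O)c1ccc(OCc2ccccc2)cc1OCc1ccccc1)c1cc(Br)ccc1OCc1ccc(OCc2ccccc2)cc1
A2 | alternative 1 | [(2S,3S)-2-[4-(benzyloxy)phenyl]-5-bromo-2,3-dihydro-1-benzofuran-3-yl][2,4-bis(benzyloxy)phenyl]methanone (trans) | Brc1ccc2c(c1)[C@H](C(=O)c1ccc(OCc3ccccc3)cc1OCc3ccccc3)[C@@H](c1ccc(OCc3ccccc3)cc1)O2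
A3 | alternative 2 | 1-[2,4-bis(benzyloxy)phenyl]-3-{3-[1-[2,4-bis(benzyloxy)phenyl]-3-(4-hydroxyphenyl)-1-oxoprop-2-en-2-yl]-4-hydroxyphenyl}propan-1-one, alkene geometry not defined because both isomers give the same quinone methide | O=C(CCc1ccc(O)c(c1)C(=Cc1ccc(O)cc1)C(=O)c1ccc(OCc2ccccc2)cc1OCc1ccccc1)c1ccc(OCc2ccccc2)cc1OCc1ccccc1
A4 | alternative 2 | 1-[2,4-bis(benzyloxy)phenyl]-3-[(2S,3S)-3-[2,4-bis(benzyloxy)benzoyl]-2-(4-hydroxyphenyl)-2,3-dihydro-1-benzofuran-5-yl]propan-1-one | O=C(CCc1ccc2c(c1)[C@H](C(=O)c1ccc(OCc3ccccc3)cc1OCc3ccccc3)[C@@H](c1ccc(O)cc1)O2)c1ccc(OCc3ccccc3)cc1OCc3ccccc3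
A5 | alternative 3 | 1-[2,4-bis(benzyloxy)phenyl]-3-(4-iodophenyl)propan-1-one | O=C(CCc1ccc(I)cc1)c1ccc(OCc2ccccc2)cc1OCc1ccccc1
A6 | alternative 3 | [2,4-bis(benzyloxy)phenyl][(2S,3R)-3-[4-(benzyloxy)phenyl]oxiran-2-yl]methanone (trans) | O=C(c1ccc(OCc2ccccc2)cc1OCc1ccccc1)[C@H]1O[C@@H]1c1ccc(OCc2ccccc2)cc1
A7 | alternative 3 | 1-[2,4-bis(benzyloxy)phenyl]-3-[(2S,3S)-3-[2,4-bis(benzyloxy)benzoyl]-2-[4-(benzyloxy)phenyl]-2,3-dihydro-1-benzofuran-5-yl]propan-1-one (identical with 26) | O=C(CCc1ccc2c(c1)[C@H](C(=O)c1ccc(OCc3ccccc3)cc1OCc3ccccc3)[C@@H](c1ccc(OCc3ccccc3)cc1)O2)c1ccc(OCc3ccccc3)cc1OCc3ccccc3
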